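## The problem

The target 15 is a 2(5H)-furanone (numbering: O1, C2 carbonyl, C3, C4, C5). It carries a methoxy group on C3, a 4-hydroxyphenyl group (ring B) on C4 and, on sp3 carbon C5, a 4-hydroxy-3-prenylbenzyl group (ring A). Only one ring has to be built, but the two aryl groups differ solely by the prenyl chain, so they must come from separate building blocks. C5 is the only stereocentre; no second centre can relay or correct it, so its (R) configuration must be set by a catalyst or reagent and then carried through untouched. This is delicate because C5–H is allylic, α to oxygen and γ to the lactone carbonyl, and its removal gives an aromatic 2-oxidofuran; once the C3 oxygen is capped as its methyl ether, the centre must not see base again. The ortho-prenylphenol of ring A is the second fragile element: acid closes it to a chroman, and its trisubstituted alkene reacts with electrophilic oxidants at least as fast as a styrene-type double bond, which excludes asymmetric olefin epoxidation or dihydroxylation once the prenyl group is present. The two phenols must also be told apart from the more acidic 3-hydroxyl that receives the methyl group. The enabling feature is that C2 and C3 form an α-keto acid unit (as its enol ether) lying between benzylic C4 and the oxygen on C5. C4 and C5–O are the two ends of an opened aryl epoxide, C2 and C3 can each be one molecule of carbon monoxide, the para oxygen of ring B marks C4 as the carbon where such an epoxide opens, and because C4 ends up sp2 only the C5–O bond needs to be stereodefined.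

## Retrosynthesis

**Deprotection and methylation (15 ⇒ 14 ⇒ 13).** The two aryl O–CH2OCH3 bonds are cut first, then the O–CH3 bond at C3. Methoxymethyl ethers are preferred to silyl or benzyl ethers because their removal needs neither fluoride (basic enough to endanger C5–H in 14) nor hydrogenolysis (prenyl), and they survive hydride, aryllithium and aqueous hydroxide earlier on. The methyl group goes on before the phenols are freed, so the only acidic hydroxyl present is the enol of 13. The forward methylation must be neutral, since base on 14 would deprotonate C5.

**Double carbonylation (13 ⇒ 11 + 2 × 12).** The bonds C4–C3, C3–C2 and C2–O1 are cut together. This removes C2 and C3 as two molecules of carbon monoxide 12 and leaves the trans epoxide 11. The neighbouring cuts are weaker: an aldol-type construction of the C4–C5 bond runs under enolising conditions with no handle on C5, and a late cross-coupling to attach ring B still leaves the stereocentre to be made on a butenolide. Compound 11 is much simpler than 13 (no lactone, no enol) and asks only for one stereodefined C–O bond. The forward reaction must open the epoxide at the benzylic carbon only, insert CO twice, and leave the other C–O bond intact.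

**Epoxide closure (11 ⇒ 10).** Only the non-benzylic epoxide carbon survives as a stereocentre, so 11 is cut at that carbon's C–O bond to give chlorohydrin 10, where the centre is held as a C–Cl bond of opposite spatial sense. Oxidative routes to 11 cannot spare the prenyl double bond. Ylide-based epoxide syntheses control the benzylic carbon instead, so any cis isomer would carry the wrong configuration at the future C5. The forward step is an SN2 closure with inversion, and both C1 epimers of 10 give epoxides with the same configuration at the carbon that matters.

**Aryl addition (10 ⇒ 9 + 6; 9 ⇐ 8 ⇐ 7).** Cutting the benzylic C–C bond of 10 separates ring B as aryllithium 9 from ring A as α-chloroaldehyde 6. Aryllithium 9 comes from bromide 8 and hence from 4-bromophenol 7. The rings stay in separate building blocks until late. The forward step must only add faster than it enolises 6; its diastereoselectivity is welcome but not essential.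

**Asymmetric chlorination (6 ⇒ 5).** The C–Cl bond of 6 is cut to leave the achiral aldehyde 5. This step creates the absolute configuration of the whole synthesis, and it is placed on a simple 3-arylpropanal, the substrate class for which enamine-catalysed α-chlorination is established. It needs high enantioselectivity and a chlorine source that ignores the prenyl alkene and the electron-rich arene.

**Ring A building block (5 ⇒ 4 ⇒ 3 ⇒ 1 + 2).** Functional-group changes lead from 5 through ester 4 to phenol 3. Cutting the aryl–prenyl bond of 3 gives commercial methyl 3-(4-hydroxyphenyl)propanoate 1 and prenyl bromide 2. Starting from 1 supplies ring A with its three-carbon chain in place, so the prenyl bond is the only C–C bond to the ring that must be made. The prenylation must be ortho-C-selective, which the blocked para position and a non-polar medium favour.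

## Roads not taken

**Alternative 1:** The cut is the C3–C4 bond of a saturated γ-lactone, leading back to the achiral, symmetric diazoacetate A1. In the forward step Rh2(4R-MPPIM)4 (dirhodium tetrakis[methyl 2-oxo-1-(3-phenylpropanoyl)imidazolidine-4(R)-carboxylate]) forms the carbene, which inserts into one of the two enantiotopic benzylic C–H bonds to give the cis lactone A2.
- Merits: the asymmetric event is a catalytic C–C bond formation on a trivially made achiral substrate, and the lactone ring and C5 arise in one step.
- Weak points for this target: the desymmetrisation needs two identical rings, so A2 has no prenyl group. The prenyl group would then have to be placed on one of two nearly identical para-substituted phenols with no basis for selectivity. Installing it earlier destroys the symmetry and turns the step into a choice between two benzylic CH2 groups that differ only by a remote substituent. A2 also sits at the wrong oxidation level: C3 is CH2 and C4 is sp3, so oxygenation at C3, oxidation to the keto lactone and methylation must follow, and the C4 centre the catalyst created is discarded.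
- Comparison: Alternative 1 is better in its early steps and in using catalytic asymmetric C–H functionalisation. The chosen plan offsets this by keeping rings A and B distinct from the start and by delivering C2 and C3 at the right oxidation level in the ring-forming step.

**Alternative 2:** The cut is O1–C2, leading to the racemic 4-hydroxycyclobutenone A4, assembled from dimethyl squarate A3, which supplies C2 to C5 with the C3 methoxy group already present. In the forward step irradiation opens the four-membered ring, the hydroxyl adds to the ketene carbon, and a cinchona-derived proton shuttle places hydrogen on one face of C5 to give the bis-silyl ether A5.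
- Merits: it is the shortest and most convergent plan, needs no O-methylation, and creates the stereocentre last from racemic material.
- Weak points: enantioselective γ-protonation of this kind of furanone precursor has no close precedent. The proton delivered is the most acidic one in A5, so the same basic catalyst, or the uncatalysed tautomerisation, can erode the result. The substitution pattern of A4 also requires the benzyl nucleophile to add to the carbonyl next to the aryl-bearing carbon, against the usual preference of aryl alkoxy cyclobutenediones; the normal regiochemistry would give the isomeric 4-methoxy-3-aryl lactone. Final desilylation with fluoride is basic.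
- Comparison: if the protonation could be made selective, Alternative 2 would be clearly shorter than the chosen route. The chosen plan offsets this with a stereocentre fixed as a C–O bond by an established catalytic reaction and never passing through a planar C5.

**Alternative 3:** The cuts are C4–aryl and C5–O1, leading to the axially chiral (aS)-2-methoxyallenoic acid A6 and aryl iodide A7. In the forward step zerovalent palladium, Pd(PPh3)4, inserts into A7, the arylpalladium engages the distal allene double bond with aryl going to the central carbon, and the carboxylate attacks C5 anti to palladium. The product is the bis(methoxymethyl) ether A8, identical with 14.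
- Merits: arylative lactonisation of allenoic acids with axial-to-central chirality transfer is a known reaction class. Ring B arrives as a simple iodide, the methoxy group is in place, and the route reaches the same late intermediate as the chosen one without an enol methylation.
- Weak points: the difficulty moves into A6. An enantioenriched 2-alkoxy allenoic acid with a benzylic CH2 on the allene terminus needs its own asymmetric synthesis or a resolution. It is prone to base-induced isomerisation to conjugated isomers, and any π-allyl pathway at palladium would leak chirality.
- Comparison: the ring-forming step is better precedented than the one chosen here, and convergence is at least equal. The chosen plan offsets this with a chiral precursor, epoxide 11, that is reached in three steps from a simple aldehyde by reactions that are individually established, and with two ring carbons supplied by carbon monoxide.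

Key step: step 8

Assumption (remark on the chemistry): in step 4 the (2R,5R) enantiomer of 2,5-diphenylpyrrolidine is taken to give the (S)-chloride 6 by chlorination of the unshielded enamine face; if the sense were opposite, the (2S,5S) amine would be used and nothing else would change.

Assumption (remark on the chemistry): iodomethane in step 8 is taken to end as acetate and iodide after it has served as the acetylcobalt promoter.

## Route

Step 1
Reactants: 1 methyl 3-(4-hydroxyphenyl)propanoate; 2 prenyl bromide (1-bromo-3-methylbut-2-ene)
Product: 3 methyl 3-[4-hydroxy-3-(3-methylbut-2-en-1-yl)phenyl]propanoate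
Conditions: NaH (1.05 equiv), toluene, 0 °C to rt; then 2, rt
Reagents that add atoms: none
Why: Ortho C-alkylation of a sodium phenoxide; in toluene the tight ion pair shields oxygen and directs the allylic bromide to the ortho carbon, after which the dienone rearomatises. The para position is occupied by the propanoate chain, and one equivalent of NaH deprotonates only the phenol.

Step 2
Reactants: 3 methyl 3-[4-hydroxy-3-(3-methylbut-2-en-1-yl)phenyl]propanoate
Product: 4 methyl 3-[4-(methoxymethoxy)-3-(3-methylbut-2-en-1-yl)phenyl]propanoate
Conditions: NaH, MOMCl, THF/DMF, 0 °C to rt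
Reagents that add atoms: chloromethyl methyl ether, COCCl
Why: Williamson-type O-alkylation of the phenoxide. The methoxymethyl acetal tolerates the hydride, organolithium and aqueous hydroxide of later steps and is removed at the end under mild acid.

Step 3
Reactants: 4 methyl 3-[4-(methoxymethoxy)-3-(3-methylbut-2-en-1-yl)phenyl]propanoate
Product: 5 3-[4-(methoxymethoxy)-3-(3-methylbut-2-en-1-yl)phenyl]propanal
Conditions: i-Bu2AlH (1.1 equiv), CH2Cl2, −78 °C; MeOH, then aq potassium sodium tartrate
Reagents that add atoms: none
Why: Partial reduction of a methyl ester with diisobutylaluminium hydride; the aluminium hemiacetal is stable at −78 °C and releases the aldehyde only on hydrolytic work-up.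

Step 4
Reactants: 5 3-[4-(methoxymethoxy)-3-(3-methylbut-2-en-1-yl)phenyl]propanal
Product: 6 (2S)-2-chloro-3-[4-(methoxymethoxy)-3-(3-methylbut-2-en-1-yl)phenyl]propanal
Conditions: NCS (1.3 equiv), (2R,5R)-2,5-diphenylpyrrolidine (10 mol %), CH2Cl2, 0 °C to rt; pentane, filtration, used at once without chromatography
Reagents that add atoms: N-chlorosuccinimide, O=C1CCC(=O)N1Cl
Why: Enamine-catalysed asymmetric α-chlorination of an aldehyde, established for 3-arylpropanals. The C2-symmetric amine forms the E-enamine with one face blocked by a phenyl group, so chlorine is delivered to the open face and the (S) centre is set by the catalyst. NCS under these neutral conditions should leave the trisubstituted alkene and the arene alone.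

Step 5
Reactants: 7 4-bromophenol
Product: 8 1-bromo-4-(methoxymethoxy)benzene
Conditions: NaH, MOMCl, THF/DMF, 0 °C to rt
Reagents that add atoms: chloromethyl methyl ether, COCCl
Why: Williamson-type O-alkylation of the phenoxide, as in step 2; the acetal is inert to butyllithium at −78 °C.

Step 6
Reactants: 8 1-bromo-4-(methoxymethoxy)benzene; 6 (2S)-2-chloro-3-[4-(methoxymethoxy)-3-(3-methylbut-2-en-1-yl)phenyl]propanal
Product: 10 (1R,2S)-2-chloro-1-[4-(methoxymethoxy)phenyl]-3-[4-(methoxymethoxy)-3-(3-methylbut-2-en-1-yl)phenyl]propan-1-ol, via [4-(methoxymethoxy)phenyl]lithium 9 (not isolated)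
Conditions: 8 (1.3 equiv), n-BuLi (1.25 equiv), THF, −78 °C; then 6 in THF, −78 °C; aq NH4Cl
Reagents that add atoms: none
Why: Bromine–lithium exchange followed by 1,2-addition of the aryllithium to an α-chloroaldehyde, which at −78 °C should outrun enolisation. Cornforth-type attack (C–Cl anti to C=O, nucleophile passing the hydrogen) gives the anti (1R,2S) chlorohydrin. The C1 epimer would be harmless because C1 later becomes sp2 C4.

Step 7
Reactants: 10 (1R,2S)-2-chloro-1-[4-(methoxymethoxy)phenyl]-3-[4-(methoxymethoxy)-3-(3-methylbut-2-en-1-yl)phenyl]propan-1-ol
Product: 11 (2R,3R)-2-[4-(methoxymethoxy)phenyl]-3-{[4-(methoxymethoxy)-3-(3-methylbut-2-en-1-yl)phenyl]methyl}oxirane (trans)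
Conditions: KOH, EtOH, 0 °C to rt; chromatography on Et3N-deactivated silica
Reagents that add atoms: none
Why: Intramolecular Williamson etherification; the alkoxide displaces chloride by SN2 with inversion, turning the (S) C–Cl centre into the (R) C–O centre that becomes C5, and the anti chlorohydrin gives the trans epoxide. The basic medium protects the acid-labile para-alkoxyaryl epoxide.

Step 8
Reactants: 11 (2R,3R)-2-[4-(methoxymethoxy)phenyl]-3-{[4-(methoxymethoxy)-3-(3-methylbut-2-en-1-yl)phenyl]methyl}oxirane; 12 carbon monoxide (two molecules incorporated)
Product: 13 (5R)-3-hydroxy-4-[4-(methoxymethoxy)phenyl]-5-{[4-(methoxymethoxy)-3-(3-methylbut-2-en-1-yl)phenyl]methyl}furan-2(5H)-one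
Conditions: CO (1 atm), Co2(CO)8 (10 mol %), MeI, aq NaOH (0.5 M), cetyltrimethylammonium bromide (10 mol %), benzene, rt; then aq NaH2PO4 to pH 5 at 0 °C
Reagents that add atoms: none
Why: Proposed new method: the closest known reaction is the Co2(CO)8 phase-transfer double carbonylation of terminal styrene oxides to 3-hydroxy-4-aryl-2(5H)-furanones, extended here to a 1,2-disubstituted aryl epoxide. Hydroxide converts Co2(CO)8 into the tetracarbonylcobaltate anion, which the ammonium salt carries into benzene and which iodomethane and CO turn into acetylcobalt tetracarbonyl; this species (or the cobaltate itself) opens the epoxide at the benzylic carbon, where the 4-(methoxymethoxy)phenyl group best stabilises positive charge, so the C–O bond at the future C5 is never broken and its (R) configuration is carried through. Migratory insertion of CO gives a β-oxy acylcobalt whose benzylic α-hydrogen is acidic enough for hydroxide to enolise it, and the enolised species takes up the second CO to give the α-keto acylcobalt. The C5 oxygen, an alkoxide after loss of any O-acetyl group to hydroxide, then attacks the terminal acyl carbon in a 5-exo-trig closure that forms C2–O1 and the furanone ring and returns the cobaltate. The keto lactone enolises into conjugation with ring B, so no new stereocentre is created and the configuration of the benzylic carbon of 11, and therefore any cis epoxide present, is immaterial. The step needs regioselective benzylic opening and carbonylation faster than β-hydride elimination or hydride-shift isomerisation of the epoxide; the para-oxygenated aryl group, the CO atmosphere and the basic medium, which also spares the epoxide from acid, are relied on for this. The product rests as its sodium enolate, which shields C5–H from exchange, and is released by careful acidification under which the methoxymethyl ethers survive.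

Step 9
Reactants: 13 (5R)-3-hydroxy-4-[4-(methoxymethoxy)phenyl]-5-{[4-(methoxymethoxy)-3-(3-methylbut-2-en-1-yl)phenyl]methyl}furan-2(5H)-one
Product: 14 (5R)-3-methoxy-4-[4-(methoxymethoxy)phenyl]-5-{[4-(methoxymethoxy)-3-(3-methylbut-2-en-1-yl)phenyl]methyl}furan-2(5H)-one
Conditions: Me3SiCHN2 (hexanes), toluene/MeOH 4:1, 0 °C to rt
Reagents that add atoms: trimethylsilyldiazomethane, C[Si](C)(C)C=[N+]=[N-]
Why: O-Methylation of an acidic enol by a diazoalkane; the enol protonates the reagent, methanol removes silicon, and the resulting methyldiazonium ion alkylates the enolate oxygen. The medium stays neutral, so C5–H is not touched, and both phenols are masked, so only the enol reacts.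

Step 10
Reactants: 14 (5R)-3-methoxy-4-[4-(methoxymethoxy)phenyl]-5-{[4-(methoxymethoxy)-3-(3-methylbut-2-en-1-yl)phenyl]methyl}furan-2(5H)-one
Product: 15 (5R)-5-{[4-hydroxy-3-(3-methylbut-2-en-1-yl)phenyl]methyl}-4-(4-hydroxyphenyl)-3-methoxyfuran-2(5H)-one
Conditions: conc. aq HCl (cat.), MeOH, 40 °C
Reagents that add atoms: none
Why: Acid-catalysed acetal exchange with methanol frees both phenols as dimethoxymethane is formed. The low acid concentration and moderate temperature are chosen to avoid cyclisation of the ortho-prenylphenol to a chroman; C5 is not labile to acid.

## Compound list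

1 | methyl 3-(4-hydroxyphenyl)propanoate | COC(=O)CCc1ccc(O)cc1 | starting material
2 | prenyl bromide (1-bromo-3-methylbut-2-ene) | CC(C)=CCBr | starting material
3 | methyl 3-[4-hydroxy-3-(3-methylbut-2-en-1-yl)phenyl]propanoate | COC(=O)CCc1ccc(O)c(CC=C(C)C)c1 | intermediate
4 | methyl 3-[4-(methoxymethoxy)-3-(3-methylbut-2-en-1-yl)phenyl]propanoate | COC(=O)CCc1ccc(OCOC)c(CC=C(C)C)c1 | intermediate
5 | 3-[4-(methoxymethoxy)-3-(3-methylbut-2-en-1-yl)phenyl]propanal | O=CCCc1ccc(OCOC)c(CC=C(C)C)c1 | intermediate
6 | (2S)-2-chloro-3-[4-(methoxymethoxy)-3-(3-methylbut-2-en-1-yl)phenyl]propanal | O=C[C@@H](Cl)Cc1ccc(OCOC)c(CC=C(C)C)c1 | intermediate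
7 | 4-bromophenol | Oc1ccc(Br)cc1 | starting material
8 | 1-bromo-4-(methoxymethoxy)benzene | COCOc1ccc(Br)cc1 | intermediate
9 | [4-(methoxymethoxy)phenyl]lithium | [Li]c1ccc(OCOC)cc1 | intermediate
10 | (1R,2S)-2-chloro-1-[4-(methoxymethoxy)phenyl]-3-[4-(methoxymethoxy)-3-(3-methylbut-2-en-1-yl)phenyl]propan-1-ol | O[C@H](c1ccc(OCOC)cc1)[C@@H](Cl)Cc1ccc(OCOC)c(CC=C(C)C)c1 | intermediate
11 | (2R,3R)-2-[4-(methoxymethoxy)phenyl]-3-{[4-(methoxymethoxy)-3-(3-methylbut-2-en-1-yl)phenyl]methyl}oxirane | COCOc1ccc(cc1)[C@H]1O[C@@H]1Cc1ccc(OCOC)c(CC=C(C)C)c1 | intermediate
12 | carbon monoxide | [C-]#[O+] | starting material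
13 | (5R)-3-hydroxy-4-[4-(methoxymethoxy)phenyl]-5-{[4-(methoxymethoxy)-3-(3-methylbut-2-en-1-yl)phenyl]methyl}furan-2(5H)-one | OC1=C(c2ccc(OCOC)cc2)[C@@H](Cc2ccc(OCOC)c(CC=C(C)C)c2)OC1=O | intermediate
14 | (5R)-3-methoxy-4-[4-(methoxymethoxy)phenyl]-5-{[4-(methoxymethoxy)-3-(3-methylbut-2-en-1-yl)phenyl]methyl}furan-2(5H)-one | COC1=C(c2ccc(OCOC)cc2)[C@@H](Cc2ccc(OCOC)c(CC=C(C)C)c2)OC1=O | intermediate
15 | (5R)-5-{[4-hydroxy-3-(3-methylbut-2-en-1-yl)phenyl]methyl}-4-(4-hydroxyphenyl)-3-methoxyfuran-2(5H)-one | COC1=C(c2ccc(O)cc2)[C@@H](Cc2ccc(O)c(CC=C(C)C)c2)OC1=O | target

## Step count and risk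

Total step count: 10. Longest linear sequence: 9 steps (steps 1 to 4 and 6 to 10, from 1 to 15); step 5 is a one-step branch.

**Step 8 (key step, proposed new method).**
- What may go wrong: opening of the internal epoxide may be slow compared with terminal styrene oxides. The secondary benzylic alkylcobalt may undergo β-hydride elimination, or the epoxide may isomerise by hydride shift, giving isomerisation in place of carbonylation. The sequence may stop after a single CO insertion. Iodomethane may alkylate the product enolate at carbon.
- Fallback (known reaction types, from 11 to 14, bypassing 13): epoxide 11 would be opened at the same benzylic carbon by dimethyl sulfoxide under mild acid catalysis and the alkoxysulfonium salt collapsed with triethylamine (Kornblum-type oxidation of an epoxide). This gives the hydroxy ketone (2R)-2-hydroxy-1-[4-(methoxymethoxy)phenyl]-3-[4-(methoxymethoxy)-3-(3-methylbut-2-en-1-yl)phenyl]propan-1-one F1 without touching the C–O bond of the stereocentre. Esterification with 2-(diethoxyphosphoryl)-2-methoxyacetic acid (carbodiimide, DMAP) gives the phosphonoacetate (2R)-1-[4-(methoxymethoxy)phenyl]-3-[4-(methoxymethoxy)-3-(3-methylbut-2-en-1-yl)phenyl]-1-oxopropan-2-yl 2-(diethoxyphosphoryl)-2-methoxyacetate F2. An intramolecular Horner–Wadsworth–Emmons reaction under LiCl and amine base then closes C3=C4 and gives 14 with the methoxy group already in place.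

**Step 6.**
- What may go wrong: the basic aryllithium may enolise the α-chloroaldehyde instead of adding to it, which would erode the configuration of the C–Cl centre and lower conversion. The aldehyde also has a limited configurational lifetime before use.
- Fallback (from 6 to 10): oxidation of 6 with NaClO2 buffered by NaH2PO4 in the presence of excess 2-methyl-2-butene (Pinnick oxidation) gives the configurationally stable acid (2S)-2-chloro-3-[4-(methoxymethoxy)-3-(3-methylbut-2-en-1-yl)phenyl]propanoic acid F3. Carbodiimide coupling with N,O-dimethylhydroxylamine gives the Weinreb amide (2S)-2-chloro-N-methoxy-N-methyl-3-[4-(methoxymethoxy)-3-(3-methylbut-2-en-1-yl)phenyl]propanamide F4. Aryllithium 9 adds once to F4 and, after a cold acidic quench, gives the ketone (2S)-2-chloro-1-[4-(methoxymethoxy)phenyl]-3-[4-(methoxymethoxy)-3-(3-methylbut-2-en-1-yl)phenyl]propan-1-one F5. Reduction with NaBH4 and CeCl3 at −78 °C (Luche conditions) gives 10 together with its C1 epimer. Both are carried on, because step 7 turns them into trans and cis epoxides with the same configuration at the carbon that becomes C5.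

**Step 1.**
- What may go wrong: O-alkylation may compete with C-alkylation, a second prenyl group may be introduced, and the ortho-prenylphenol may cyclise.
- Fallback (from 1 to 3): O-alkylation of 1 with 3-chloro-3-methylbut-1-yne (K2CO3, KI, catalytic CuI, acetone) gives the propargyl ether methyl 3-{4-[(2-methylbut-3-yn-2-yl)oxy]phenyl}propanoate F6. Semi-hydrogenation over Pd on CaCO3 poisoned with Pb(OAc)2 and quinoline gives the allyl ether methyl 3-{4-[(2-methylbut-3-en-2-yl)oxy]phenyl}propanoate F7. Heating F7 brings about the aromatic Claisen rearrangement, which delivers the allyl unit to the ortho carbon with transposition of its ends and gives 3 with complete C-regiocontrol.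

**Step 10.**
- What may go wrong: acid may cyclise the ortho-prenylphenol onto its alkene, cleavage of the second acetal may be slow, and the lactone may undergo methanolysis on prolonged exposure.
- Fallback (from 14 to 15): treatment of 14 with trimethylsilyl triflate and 2,2′-bipyridyl in CH2Cl2 at 0 °C converts aryl methoxymethyl ethers, through pyridinium-type intermediates and without free Brønsted acid, into the bis(trimethylsilyl) ether (5R)-3-methoxy-4-{4-[(trimethylsilyl)oxy]phenyl}-5-{[3-(3-methylbut-2-en-1-yl)-4-[(trimethylsilyl)oxy]phenyl]methyl}furan-2(5H)-one F8. Water in the work-up hydrolyses F8 to 15.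

## Further compounds

F1 | step 8 | (2R)-2-hydroxy-1-[4-(methoxymethoxy)phenyl]-3-[4-(methoxymethoxy)-3-(3-methylbut-2-en-1-yl)phenyl]propan-1-one | O=C(c1ccc(OCOC)cc1)[C@H](O)Cc1ccc(OCOC)c(CC=C(C)C)c1
F2 | step 8 | (2R)-1-[4-(methoxymethoxy)phenyl]-3-[4-(methoxymethoxy)-3-(3-methylbut-2-en-1-yl)phenyl]-1-oxopropan-2-yl 2-(diethoxyphosphoryl)-2-methoxyacetate (both epimers at the phosphonate carbon) | O=C(c1ccc(OCOC)cc1)[C@H](OC(=O)C(OC)P(=O)(OCC)OCC)Cc1ccc(OCOC)c(CC=C(C)C)c1
F3 | step 6 | (2S)-2-chloro-3-[4-(methoxymethoxy)-3-(3-methylbut-2-en-1-yl)phenyl]propanoic acid | OC(=O)[C@@H](Cl)Cc1ccc(OCOC)c(CC=C(C)C)c1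
F4 | step 6 | (2S)-2-chloro-N-methoxy-N-methyl-3-[4-(methoxymethoxy)-3-(3-methylbut-2-en-1-yl)phenyl]propanamide | CON(C)C(=O)[C@@H](Cl)Cc1ccc(OCOC)c(CC=C(C)C)c1
F5 | step 6 | (2S)-2-chloro-1-[4-(methoxymethoxy)phenyl]-3-[4-(methoxymethoxy)-3-(3-methylbut-2-en-1-yl)phenyl]propan-1-one | O=C(c1ccc(OCOC)cc1)[C@@H](Cl)Cc1ccc(OCOC)c(CC=C(C)C)c1
F6 | step 1 | methyl 3-{4-[(2-methylbut-3-yn-2-yl)oxy]phenyl}propanoate | COC(=O)CCc1ccc(OC(C)(C)C#C)cc1
F7 | step 1 | methyl 3-{4-[(2-methylbut-3-en-2-yl)oxy]phenyl}propanoate | COC(=O)CCc1ccc(OC(C)(C)C=C)cc1
F8 | step 10 | (5R)-3-methoxy-4-{4-[(trimethylsilyl)oxy]phenyl}-5-{[3-(3-methylbut-2-en-1-yl)-4-[(trimethylsilyl)oxy]phenyl]methyl}furan-2(5H)-one | COC1=C(c2ccc(O[Si](C)(C)C)cc2)[C@@H](Cc2ccc(O[Si](C)(C)C)c(CC=C(C)C)c2)OC1=O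
A1 | alternative 1 | 1,3-bis{4-[(tert-butyldimethylsilyl)oxy]phenyl}propan-2-yl diazoacetate | [N-]=[N+]=CC(=O)OC(Cc1ccc(O[Si](C)(C)C(C)(C)C)cc1)Cc1ccc(O[Si](C)(C)C(C)(C)C)cc1
A2 | alternative 1 | cis-(4S,5R)-4-{4-[(tert-butyldimethylsilyl)oxy]phenyl}-5-{4-[(tert-butyldimethylsilyl)oxy]benzyl}dihydrofuran-2(3H)-one | O=C1C[C@@H](c2ccc(O[Si](C)(C)C(C)(C)C)cc2)[C@@H](Cc2ccc(O[Si](C)(C)C(C)(C)C)cc2)O1
A3 | alternative 2 | dimethyl squarate (3,4-dimethoxycyclobut-3-ene-1,2-dione) | COC1=C(OC)C(=O)C1=O
A4 | alternative 2 | racemic 3-{4-[(tert-butyldimethylsilyl)oxy]phenyl}-4-{[4-[(tert-butyldimethylsilyl)oxy]-3-(3-methylbut-2-en-1-yl)phenyl]methyl}-4-hydroxy-2-methoxycyclobut-2-en-1-one | COC1=C(c2ccc(O[Si](C)(C)C(C)(C)C)cc2)C(O)(Cc2ccc(O[Si](C)(C)C(C)(C)C)c(CC=C(C)C)c2)C1=O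
A5 | alternative 2 | (5R)-4-{4-[(tert-butyldimethylsilyl)oxy]phenyl}-5-{[4-[(tert-butyldimethylsilyl)oxy]-3-(3-methylbut-2-en-1-yl)phenyl]methyl}-3-methoxyfuran-2(5H)-one | COC1=C(c2ccc(O[Si](C)(C)C(C)(C)C)cc2)[C@@H](Cc2ccc(O[Si](C)(C)C(C)(C)C)c(CC=C(C)C)c2)OC1=O
A6 | alternative 3 | (aS)-2-methoxy-5-[4-(methoxymethoxy)-3-(3-methylbut-2-en-1-yl)phenyl]penta-2,3-dienoic acid | COC(C(O)=O)=[C@@]=C([H])Cc1ccc(OCOC)c(CC=C(C)C)c1
A7 | alternative 3 | 1-iodo-4-(methoxymethoxy)benzene | COCOc1ccc(I)cc1
A8 | alternative 3 | (5R)-3-methoxy-4-[4-(methoxymethoxy)phenyl]-5-{[4-(methoxymethoxy)-3-(3-methylbut-2-en-1-yl)phenyl]methyl}furan-2(5H)-one (identical with 14) | COC1=C(c2ccc(OCOC)cc2)[C@@H](Cc2ccc(OCOC)c(CC=C(C)C)c2)OC1=O
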